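**Retrosynthetic overview**
1. Feature: the target is a meso cyclobutane (C1–C4) whose neighbouring carbons C1 and C2 carry two identical arylethynyl arms on the same face. C1, C2, the two ring-bound alkyne carbons (Ca on C2, Ca' on C1) and the thiophene-bound alkyne carbon Cb of one arm can be tied into a cyclopentane-1,3-dione ring (Ca, Ca' as C=O, Cb as CH2) fused along C1–C2, so the cis relationship is stored as a cis ring junction.
2. Late disconnections: thiophene–Cb' by Sonogashira coupling, and Ca'≡Cb' by Corey–Fuchs homologation of cis aldehyde 9.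
3. Clamp opening: hydride addition at Ca' of vinylogous acyl triflate 7 and Grob-type cleavage of Ca'–Cb unveil the Ca≡Cb alkyne. Triflate 7 comes from dione 3 by palladium-catalysed arylation at Cb and O-triflation.
4. Key disconnection: C1–C4 and C2–C3, that is, [2+2] photocycloaddition of ethylene 2 to the C1=C2 alkene of cyclopent-4-ene-1,3-dione 1.
5. Ring order: the clamp ring and the four thiophenes are bought, the cyclobutane is the only ring made (step 1), and the clamp ring is cut open in step 4.

Key step: step 1

Remark on the chemistry: 3 and 15 are meso. Compounds 7–14 are chiral and are carried as racemates (SMILES show one enantiomer, relative configuration only). This suffices because the second identical arm restores the mirror plane. Compound 6 is drawn as its enol, whose two tautomers interconvert.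

**Step 1**
Reactants: 1 cyclopent-4-ene-1,3-dione; 2 ethylene
Product: 3 (1R,5S)-bicyclo[3.2.0]heptane-2,4-dione (cis-fused, meso)
Conditions: C2H4 (bubbled, saturated), CH2Cl2 (0.02 M), hν (365 nm, immersion reactor), -78 °C
Reagents that add atoms: none
Why: Excitation of the weak long-wavelength n,pi* band of pale yellow 1 and intersystem crossing give the triplet enedione, which bonds through one alkene carbon to ethylene (C1–C4) to give a triplet 1,4-diradical that recombines after spin inversion to form C2–C3. The closest known reaction type is the enone–alkene [2+2] photocycloaddition as run with ethylene on cyclopentenones, maleic anhydride and maleimides. The cyclobutane is the only ring closed, in an intermolecular two-bond [2+2] mode whose ring-closing event is the 1,4-diradical recombination. Both new stereocentres (C1 and C5 of 3, the later C1 and C2 of the target) are controlled by the five-membered clamp ring, since the strain of a trans junction between a four- and a five-membered ring rules that isomer out and later enolisation toward these carbons has no other outcome than the cis junction. Regio- and facial selectivity are not at issue because both partners are symmetric and 1 is planar, whereas chemoselectivity is needed for C=C over C=O addition, favoured because ethylene is not electron-rich and is a poor oxetane partner, and for cross-addition over dimerisation of 1, secured by keeping 1 dilute in ethylene-saturated solvent at -78 °C. Light of 365 nm is taken up by 1 alone, so that 3 and its enol, which absorb only at much shorter wavelength, stay out of a second de Mayo-type addition of ethylene and out of alpha-cleavage.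

**Step 2**
Reactants: 3 (1R,5S)-bicyclo[3.2.0]heptane-2,4-dione; 4 5-bromo-2,2'-bithiophene
Product: 6 3-(2,2'-bithiophen-5-yl)-cis-bicyclo[3.2.0]heptane-2,4-dione (enol tautomer drawn), via potassium enolate 5 (not isolated)
Conditions: Pd(OAc)2 (3 mol%), XPhos (6 mol%), K3PO4 (2.5 equiv), 1,4-dioxane, 90 °C; then 1 M HCl
Reagents that add atoms: none
Why: Palladium-catalysed alpha-arylation of a cyclic 1,3-dione (Buchwald–Hartwig type enolate arylation), in which K3PO4 forms only the stabilised C3 enolate, the bulky biaryl phosphine drives C–C reductive elimination from the arylpalladium dionate, the more acidic product is parked as enolate 5 so that a second arylation is blocked, and the bridgehead centres cannot be lost because the clamp ring permits only the cis junction.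

**Step 3**
Reactants: 6 3-(2,2'-bithiophen-5-yl)-cis-bicyclo[3.2.0]heptane-2,4-dione
Product: 7 (±)-cis-3-(2,2'-bithiophen-5-yl)-4-oxobicyclo[3.2.0]hept-2-en-2-yl trifluoromethanesulfonate
Conditions: Tf2O (1.2 equiv), pyridine (2 equiv), CH2Cl2, -78 °C to 0 °C
Reagents that add atoms: trifluoromethanesulfonic anhydride, O=S(=O)(OS(=O)(=O)C(F)(F)F)C(F)(F)F
Why: O-sulfonylation of the enol of a 2-aryl-1,3-dione to a vinylogous acyl triflate, in which the two oxygen atoms are equivalent through tautomerism so that one racemic triflate should form and no stereocentre is touched.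

**Step 4**
Reactants: 7 (±)-cis-3-(2,2'-bithiophen-5-yl)-4-oxobicyclo[3.2.0]hept-2-en-2-yl trifluoromethanesulfonate
Product: 11 (±)-cis-{2-[(2,2'-bithiophen-5-yl)ethynyl]cyclobutyl}methanol, via lithium carbinolate 8 (not isolated), via aldehyde 9 (not isolated), via lithium alkoxide 10 (not isolated)
Conditions: LiEt3BH (2.2 equiv), THF, -78 °C to rt; then H2O
Reagents that add atoms: none
Why: Tandem 1,2-hydride addition and Grob-type fragmentation of a vinylogous acyl triflate, in which hydride adds to the ketone from the convex face to give carbinolate 8 (its new centre is lost again at once and needs no control), the C2–C3 bond of 8 lies anti-periplanar to the C4–OTf bond across the alkene and breaks on warming with loss of triflate and release of ring strain to give the aryl alkyne and aldehyde 9, and the second equivalent of hydride traps 9 as alkoxide 10 before any alkoxide can enolise it, so that C1 and C5 pass unchanged into the cis-disubstituted cyclobutane.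

**Step 5**
Reactants: 11 (±)-cis-{2-[(2,2'-bithiophen-5-yl)ethynyl]cyclobutyl}methanol
Product: 9 (±)-cis-2-[(2,2'-bithiophen-5-yl)ethynyl]cyclobutane-1-carbaldehyde
Conditions: TEMPO (10 mol%), PhI(OAc)2 (1.1 equiv), CH2Cl2, 0 °C to rt
Reagents that add atoms: none
Why: Oxoammonium-mediated (TEMPO/PhI(OAc)2) oxidation of a primary alcohol, chosen because it runs without base and stops at the aldehyde, so the epimerisable carbon next to the formyl group should keep the cis configuration while thiophenes and alkyne stay inert.

**Step 6**
Reactants: 9 (±)-cis-2-[(2,2'-bithiophen-5-yl)ethynyl]cyclobutane-1-carbaldehyde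
Product: 12 (±)-cis-5-{[2-(2,2-dibromoethenyl)cyclobutyl]ethynyl}-2,2'-bithiophene
Conditions: CBr4, PPh3, Zn dust (2 equiv each), CH2Cl2, rt, 24 h; then 9, 0 °C to rt
Reagents that add atoms: carbon tetrabromide, BrC(Br)(Br)Br
Why: Ramirez dibromoolefination (first stage of the Corey–Fuchs sequence) with the ylide Ph3P=CBr2 pre-formed with zinc, a non-basic Wittig-type reaction that adds the last carbon Cb' without enolising the aldehyde, so the cis relationship is carried over.

**Step 7**
Reactants: 12 (±)-cis-5-{[2-(2,2-dibromoethenyl)cyclobutyl]ethynyl}-2,2'-bithiophene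
Product: 14 (±)-cis-5-[(2-ethynylcyclobutyl)ethynyl]-2,2'-bithiophene, via lithium acetylide 13 (not isolated)
Conditions: n-BuLi (2.05 equiv), THF, -78 °C, 1 h; then H2O, -78 °C to rt
Reagents that add atoms: none
Why: Second stage of the Corey–Fuchs sequence, in which bromine–lithium exchange, loss of LiBr with a Fritsch–Buttenberg–Wiechell type 1,2-hydrogen shift and deprotonation give acetylide 13 faster than n-BuLi can attack the propargylic cyclobutane C–H at -78 °C, and the proton quench also erases any stray lithiation at the free thiophene alpha position, which is why the alkyne is isolated rather than zincated and coupled in the same flask.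

**Step 8**
Reactants: 14 (±)-cis-5-[(2-ethynylcyclobutyl)ethynyl]-2,2'-bithiophene; 4 5-bromo-2,2'-bithiophene
Product: 15 isocardopatine, (1R,2S)-1,2-bis[(2,2'-bithiophen-5-yl)ethynyl]cyclobutane (cis, meso)
Conditions: PdCl2(PhCN)2 (3 mol%), [HP(t-Bu)3]BF4 (6 mol%), CuI (2 mol%), i-Pr2NH, 1,4-dioxane, rt, degassed, dark
Reagents that add atoms: none
Why: Sonogashira coupling with a bulky electron-rich phosphine that lets the 2-bromothiophene add oxidatively to zerovalent palladium at room temperature, so the amine base cannot epimerise the propargylic centres, the cis-1,2-dialkynylcyclobutane stays far below the temperature of its Cope-type rearrangement, and the second identical arm turns the racemic precursor into the meso target.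

**Compound list**
1 | cyclopent-4-ene-1,3-dione | O=C1CC(=O)C=C1 | starting material
2 | ethylene | C=C | starting material
3 | (1R,5S)-bicyclo[3.2.0]heptane-2,4-dione (cis-fused, meso) | O=C1CC(=O)[C@@H]2CC[C@H]12 | intermediate
4 | 5-bromo-2,2'-bithiophene | Brc1ccc(-c2cccs2)s1 | starting material
5 | potassium enolate of 6 | [K+].[O-]C1=C(c3ccc(-c4cccs4)s3)C(=O)[C@@H]2CC[C@H]12 | intermediate
6 | 3-(2,2'-bithiophen-5-yl)-cis-bicyclo[3.2.0]heptane-2,4-dione, drawn as enol | OC1=C(c3ccc(-c4cccs4)s3)C(=O)[C@@H]2CC[C@H]12 | intermediate
7 | (±)-cis-3-(2,2'-bithiophen-5-yl)-4-oxobicyclo[3.2.0]hept-2-en-2-yl trifluoromethanesulfonate | O=S(=O)(OC1=C(c3ccc(-c4cccs4)s3)C(=O)[C@@H]2CC[C@H]12)C(F)(F)F | intermediate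
8 | lithium (±)-3-(2,2'-bithiophen-5-yl)-4-(trifluoromethylsulfonyloxy)-cis-bicyclo[3.2.0]hept-3-en-2-olate (hydride on the convex face) | [Li]O[C@H]1C(c3ccc(-c4cccs4)s3)=C(OS(=O)(=O)C(F)(F)F)[C@H]2CC[C@@H]12 | intermediate
9 | (±)-cis-2-[(2,2'-bithiophen-5-yl)ethynyl]cyclobutane-1-carbaldehyde | O=C[C@@H]1CC[C@@H]1C#Cc1ccc(-c2cccs2)s1 | intermediate
10 | lithium alkoxide of 11 | [Li]OC[C@@H]1CC[C@@H]1C#Cc1ccc(-c2cccs2)s1 | intermediate
11 | (±)-cis-{2-[(2,2'-bithiophen-5-yl)ethynyl]cyclobutyl}methanol | OC[C@@H]1CC[C@@H]1C#Cc1ccc(-c2cccs2)s1 | intermediate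
12 | (±)-cis-5-{[2-(2,2-dibromoethenyl)cyclobutyl]ethynyl}-2,2'-bithiophene | BrC(Br)=C[C@@H]1CC[C@@H]1C#Cc1ccc(-c2cccs2)s1 | intermediate
13 | lithium acetylide of 14 | [Li]C#C[C@@H]1CC[C@@H]1C#Cc1ccc(-c2cccs2)s1 | intermediate
14 | (±)-cis-5-[(2-ethynylcyclobutyl)ethynyl]-2,2'-bithiophene | C#C[C@@H]1CC[C@@H]1C#Cc1ccc(-c2cccs2)s1 | intermediate
15 | isocardopatine, (1R,2S)-1,2-bis[(2,2'-bithiophen-5-yl)ethynyl]cyclobutane | C(#C[C@@H]1CC[C@@H]1C#Cc1ccc(-c2cccs2)s1)c1ccc(-c2cccs2)s1 | target

**Total step count:** 8. **Longest linear sequence:** 8 steps (1 to 15).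

**Steps most likely to fail**

1. Step 1 (key step).
   - What may go wrong: photodimerisation of the enedione, oxetane formation at a carbonyl group, hydrogen abstraction by the excited enedione, or onward photoreaction of the enolised product may outrun the cross-addition.
   - Fallback (sets out from 2, returns at 3): the second carbonyl group would be masked at the alcohol level, so that a plain cyclopentenone is the chromophore and the photoproduct is a saturated ketone. Ethylene 2 would be added under Pyrex-filtered light (CH2Cl2, -78 °C) to commercial (±)-4-(tert-butyldimethylsilyloxy)cyclopent-2-en-1-one, anti to the silyl ether. This would give (±)-exo-4-(tert-butyldimethylsilyloxy)-cis-bicyclo[3.2.0]heptan-2-one F1. Aqueous HF in MeCN would free (±)-exo-4-hydroxy-cis-bicyclo[3.2.0]heptan-2-one F2. IBX in hot EtOAc would then oxidise the beta-hydroxy ketone to dione 3.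

2. Step 4.
   - What may go wrong: hydride attack at the triflate-bearing carbon or at sulfur instead of the carbonyl group, or reluctance of the five-membered carbinolate to fragment, would stall the clamp opening.
   - Fallback (sets out from 7, returns at 9, so step 5 is also bypassed): the clamp would be cut by an Eschenmoser–Tanabe fragmentation.
     - Palladium-catalysed formate reduction of the vinyl triflate (Pd(OAc)2, PPh3, HCO2H, Et3N, DMF, 60 °C) would give (±)-cis-3-(2,2'-bithiophen-5-yl)bicyclo[3.2.0]hept-3-en-2-one F3.
     - Weitz–Scheffer epoxidation (H2O2, NaOH, MeOH, 0 °C) from the convex face would give (±)-exo-3,4-epoxy-3-(2,2'-bithiophen-5-yl)-cis-bicyclo[3.2.0]heptan-2-one F4.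
     - TsNHNH2 in AcOH/CH2Cl2 (-20 °C to rt) would form the tosylhydrazone of the epoxy ketone F5.
     - F5 should fragment in the flask to racemic aldehyde 9 under weakly acidic, non-epimerising conditions.

3. Step 2.
   - What may go wrong: slow reductive elimination from the chelating palladium dionate, hydrodebromination of 4, or C–H self-arylation at its free thiophene alpha position would erode the coupling.
   - Fallback (sets out from 3, returns at 6): the polarity would be inverted so that the dione is the electrophile. PhI(OAc)2 and Na2CO3 in aqueous EtOH at rt would convert 3 into the phenyliodonium ylide 3-(phenyl-lambda3-iodanylidene)-cis-bicyclo[3.2.0]heptane-2,4-dione F6. Suzuki-type coupling with commercial 2,2'-bithiophene-5-boronic acid pinacol ester (Pd(OAc)2, LiOH, DME/H2O, 50 °C, acidic work-up) would then give 6.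

**Further compounds**
F1 | step 1 | (±)-exo-4-(tert-butyldimethylsilyloxy)-cis-bicyclo[3.2.0]heptan-2-one | O=C1C[C@H](O[Si](C)(C)C(C)(C)C)[C@H]2CC[C@@H]12
F2 | step 1 | (±)-exo-4-hydroxy-cis-bicyclo[3.2.0]heptan-2-one | O=C1C[C@H](O)[C@H]2CC[C@@H]12
F3 | step 4 | (±)-cis-3-(2,2'-bithiophen-5-yl)bicyclo[3.2.0]hept-3-en-2-one | C1=C(c3ccc(-c4cccs4)s3)C(=O)[C@@H]2CC[C@H]12
F4 | step 4 | (±)-exo-3,4-epoxy-3-(2,2'-bithiophen-5-yl)-cis-bicyclo[3.2.0]heptan-2-one | O=C1[C@]3(c4ccc(-c5cccs5)s4)O[C@@H]3[C@H]2CC[C@@H]12
F5 | step 4 | tosylhydrazone of the epoxy ketone F4 | Cc1ccc(cc1)S(=O)(=O)NN=C1[C@]3(c4ccc(-c5cccs5)s4)O[C@@H]3[C@H]2CC[C@@H]12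
F6 | step 2 | 3-(phenyl-lambda3-iodanylidene)-cis-bicyclo[3.2.0]heptane-2,4-dione (phenyliodonium ylide) | [O-]C1=C([I+]c3ccccc3)C(=O)[C@@H]2CC[C@H]12
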